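**Analysis of the target**

The target is a cyclohexene, numbered here C1(Me)=C2–C3–C4–C5–C6. C3 carries ring ArS, a 2-hydroxyphenyl ring with an (E)-2-(3,5-dihydroxyphenyl)ethenyl arm para to its hydroxyl. C4 carries a 2,4-dihydroxybenzoyl group (ketone ring ArK), C5 carries a 2,4-dihydroxyphenyl ring (ArR), and C6 is a methylene. The three contiguous stereocentres are C3 (R), C4 (R) and C5 (S). The substituents alternate between the ring faces, so ArS and ArR are cis to each other and the aroyl group is trans to both, which places all three equatorial in the half-chair. C4 is alpha to the ketone and can be equilibrated, and the required configuration is the thermodynamic one. C3 and C5 cannot be corrected, are 1,3-related and not bonded to each other, and must each be set absolutely. Sensitive features are seven phenols on electron-rich rings, a light- and acid-sensitive (E)-stilbene, a trisubstituted alkene that a neighbouring phenol can add to under acid, and a ketone flanked by two ortho-hydroxyaryl groups that can ketalise. The difficulty is three adjacent tertiary carbons, each bearing a bulky ortho-oxygenated aryl or aroyl group, with absolute control at the two outer ones. The strategy rests on three observations: C5 is beta and C4 alpha to the aryl ketone; C3 is a benzylic carbon allylic to C2; and the C1=C2 alkene is what a vinyl group on C3 and a methallyl group on C5 give on ring closure. The C5–ArR bond therefore maps onto conjugate arylation of an enone, and the C3–C4 bond onto branched allylation of the resulting enolate.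

**Retrosynthetic reasoning**

23 from 22. The seven phenols are unmasked last. Methoxymethyl ethers are used on every phenol because they survive organolithium, organomagnesium and organozinc reagents, fluoride, the ruthenium carbene, alkoxide base and palladium, and leave under mild acid without touching the alkenes by reduction or oxidation.

22 from 18 and 21. The aryl–vinyl bond of the stilbene is cut. The stilbene alkene would compete in olefin metathesis and is light-sensitive, so it is introduced after the ring is closed. An aryl bromide on ArS is inert to the rhodium, iridium and ruthenium steps and serves as the handle for a Heck coupling with styrene 21.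

18 from 17. The C1=C2 bond is cut by ring-closing metathesis, leading back to an acyclic ketone with a vinyl group on C3 and a methallyl group on C5. Once the ring exists, C4 can be equilibrated to the all-equatorial arrangement, so the acyclic step does not have to control C4 perfectly.

17 from 8, 10 and 15. Two bonds are cut in one operation. C5–ArR is cut as conjugate addition of arylzinc 10 to dienone 8 under a chiral rhodium–diene catalyst, with the enolate held as a silyl enol ether. C3–C4 is cut as attack of that enolate on the aryl-bearing terminus of the allyl unit from carbonate 15 under an iridium–phosphoramidite catalyst. C5 and C3 are then set by two different catalysts, so their cis relationship is a matter of pairing ligand enantiomers.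

8 from 6 and 7, 6 from 5, 5 from 2 and 3. Dienone 8 has a CH2 group between the enone and a 1,1-disubstituted alkene. Base moves that alkene into conjugation, so an aldol condensation of an aryl methyl ketone with a beta,gamma-unsaturated aldehyde is avoided. The C2=C3 enone bond is instead made under neutral conditions by cross-metathesis of aryl vinyl ketone 6 with diene 7. Ketone 6 comes from allylic alcohol 5, made by adding arylmagnesium bromide 4, formed from 2 by magnesium insertion, to 3.

10 from 2, 2 from 1. The arylzinc is made from bromide 2 by bromine–lithium exchange to aryllithium 9 and transfer to zinc. The bromide fixes the position of the metal, which ortho-lithiation of a resorcinol diether would not. Lithium is chosen here so that 10 carries no magnesium salts into the fluoride-mediated stage of the key step. Bromide 2 therefore serves both ArK and ArR.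

15 from 14, 13, 12 and 11. The linear cinnamyl carbonate is taken back through alcohol 14 and ester 13 to aldehyde 12 by olefination, reduction and acylation, and 12 comes from 11 by protection. The linear isomer is used because the iridium catalyst converts it cleanly into the branched product.

21 from 20 and 19. The styrene comes from a protected benzaldehyde by methylenation.

**Alternatives that were turned down**

Alternative 1: gold-catalysed enyne cycloisomerisation.
- Disconnection: the C1–C6 bond is cut, leading to the 1,5-enyne A2, in which only C3 is stereogenic.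
- Forward key step: Ph3PAuNTf2 (monovalent gold) activates the alkyne, and the terminal alkene carbon C6 attacks the methyl-bearing alkyne carbon C1. The cation at C5 is stabilised by ArR, C4 loses a proton, and protodeauration gives the cyclohexa-1,4-diene A1.
- For: one catalytic, atom-economic step closes the carbocycle with the methyl alkene already in place, and only one stereocentre has to be made beforehand. On ring formation this is stronger than the chosen route, which needs a separate metathesis.
- Against: A2 is a gamma,delta-alkynyl ketone, and attack of the carbonyl oxygen on the activated alkyne (furan formation) or the usual five-membered closure of 1,5-enynes can compete. A1 still lacks C4 and C5 as stereocentres. They would have to come from conjugate reduction of a tetrasubstituted enone flanked by two aryl groups, controlled only by C3, on a 1,4-diene that aromatises or isomerises easily. The masked aldehyde on ArS also costs extra steps to the stilbene.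
- Comparison: the chosen route sets C5 and C3 directly by catalysts and leaves only C4 to thermodynamics.

Alternative 2: ring-contracting Ireland–Claisen rearrangement.
- Disconnection: the C3–C4 bond is cut with ring contraction, leading to the delta-lactone A4.
- Forward key step: the lactone enolate is O-silylated and rearranges through a boat transition state enforced by the ring. C3–C4 forms as the C1–O bond breaks, giving the all-cis acid A3.
- For: chirality transfer to C3 is intramolecular and predictable, the carbocycle and C3–C4 form together, and no transition metal is needed. On the C3/C5 relationship it is at least as secure as pairing two catalysts, because no matched or mismatched combination can arise.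
- Against: A4 needs a tertiary, styryl-substituted carbinol centre set relative to the aryl-bearing carbon. That centre ionises easily and is destroyed in the step. A3 is the wrong C4 epimer and a carboxylic acid, so a hindered acid must be converted into the aryl ketone and then epimerised.
- Comparison: the chosen route carries ArK in from the start as part of the enone and is shorter.

Alternative 3: Stetter ring closure, then reductive alkene transposition.
- Disconnection: the C2–C3 bond is cut, leading to the enal A6, a (Z)-2-methyl enal tethered to an arylidene ketone.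
- Forward key step: a triazolium-derived N-heterocyclic carbene converts the aldehyde carbon into an acyl anion equivalent that adds to the ArS-bearing carbon, closing the cyclohexenone A5.
- For: the closure is organocatalytic, and in A5 both C3 and C4 are alpha to a carbonyl, so the all-trans array can be reached by equilibration with only C5 set beforehand. On the number of centres needing absolute control this is stronger than the chosen route.
- Against: the enal must have the less stable Z geometry. Enals also divert to homoenolate pathways with carbenes, and a trisubstituted, alpha-branched arylidene ketone is a poor Stetter acceptor. The ring carbonyl is on the wrong carbon and must be removed with an allylic shift (sulfonylhydrazone formation selective over the aryl ketone, then hydride reduction), after which C3 can no longer be corrected.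
- Comparison: the chosen route has no oxidation-state detour and forms two skeletal bonds in its key step.

Key step: step 10

Assumption: the ligand enantiomers named in step 10 follow the accepted facial models of the two catalyst families; because C5 and C3 are set by separate catalysts, an opposite sense found at either centre is corrected by using the mirror-image ligand for that catalyst alone.

**Route**

Step 1
Reactants: 1 4-bromoresorcinol
Product: 2 1-bromo-2,4-bis(methoxymethoxy)benzene
Conditions: MOMCl (2.5 equiv), i-Pr2NEt (3 equiv), CH2Cl2, 0 °C to rt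
Reagents that add atoms: chloromethyl methyl ether, COCCl
Why: Williamson-type O-alkylation of both phenols with a reactive alpha-chloro ether; the amine takes up the HCl.

Step 2
Reactants: 2 1-bromo-2,4-bis(methoxymethoxy)benzene; 3 acrolein
Product: 5 racemic 1-[2,4-bis(methoxymethoxy)phenyl]prop-2-en-1-ol, via [2,4-bis(methoxymethoxy)phenyl]magnesium bromide 4 (not isolated)
Conditions: Mg turnings (1.3 equiv, I2 crystal), THF, 40 °C; then 3 (1.2 equiv), −40 °C to 0 °C; aq. NH4Cl
Reagents that add atoms: none
Why: Magnesium inserts into the aryl C–Br bond to give Grignard reagent 4, which adds 1,2 to the aldehyde of the enal (Grignard addition); the methoxymethyl ethers are inert to it, and the new carbinol centre is removed in step 3, so it is left racemic.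

Step 3
Reactants: 5 racemic 1-[2,4-bis(methoxymethoxy)phenyl]prop-2-en-1-ol
Product: 6 1-[2,4-bis(methoxymethoxy)phenyl]prop-2-en-1-one
Conditions: MnO2 (10 equiv), CH2Cl2, rt; filtered and used at once
Reagents that add atoms: none
Why: Heterogeneous oxidation of an alcohol that is both allylic and benzylic; filtration alone isolates the polymerisation-prone aryl vinyl ketone.

Step 4
Reactants: 6 1-[2,4-bis(methoxymethoxy)phenyl]prop-2-en-1-one; 7 2-methylpenta-1,4-diene
Product: 8 (2E)-1-[2,4-bis(methoxymethoxy)phenyl]-5-methylhexa-2,5-dien-1-one
Conditions: second-generation Grubbs catalyst (H2IMes)(PCy3)Cl2Ru=CHPh (3 mol %), 7 (4 equiv), 1,4-benzoquinone (10 mol %), CH2Cl2, 40 °C, sealed vessel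
Reagents that add atoms: none
Why: Olefin cross-metathesis between an electron-poor vinyl ketone and the monosubstituted alkene of 7 should give the E-enone, while the 1,1-disubstituted alkene reacts far more slowly; neutral conditions keep the skipped diene out of conjugation, and benzoquinone suppresses ruthenium hydride migration.

Step 5
Reactants: 2 1-bromo-2,4-bis(methoxymethoxy)benzene
Product: 10 [2,4-bis(methoxymethoxy)phenyl]zinc chloride, via [2,4-bis(methoxymethoxy)phenyl]lithium 9 (not isolated)
Conditions: n-BuLi (1.05 equiv), THF, −78 °C; then ZnCl2 (1.1 equiv, THF), −78 °C to rt; used as solution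
Reagents that add atoms: zinc chloride, Cl[Zn]Cl
Why: Bromine–lithium exchange gives aryllithium 9, and lithium-to-zinc transmetalation then gives the mild aryl donor needed for the rhodium step, free of magnesium salts that would consume fluoride in the second stage of step 10.

Step 6
Reactants: 11 5-bromo-2-hydroxybenzaldehyde
Product: 12 5-bromo-2-(methoxymethoxy)benzaldehyde
Conditions: MOMCl (1.5 equiv), i-Pr2NEt (2 equiv), CH2Cl2, 0 °C to rt
Reagents that add atoms: chloromethyl methyl ether, COCCl
Why: O-alkylation of the hydrogen-bonded phenol with the reactive chloro ether under amine base.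

Step 7
Reactants: 12 5-bromo-2-(methoxymethoxy)benzaldehyde
Product: 13 ethyl (2E)-3-[5-bromo-2-(methoxymethoxy)phenyl]prop-2-enoate
Conditions: (EtO)2P(O)CH2CO2Et, NaH, THF, 0 °C to rt
Reagents that add atoms: triethyl phosphonoacetate, CCOC(=O)CP(=O)(OCC)OCC
Why: Horner–Wadsworth–Emmons olefination of an aryl aldehyde with a stabilised phosphonate anion gives the E-cinnamate.

Step 8
Reactants: 13 ethyl (2E)-3-[5-bromo-2-(methoxymethoxy)phenyl]prop-2-enoate
Product: 14 (2E)-3-[5-bromo-2-(methoxymethoxy)phenyl]prop-2-en-1-ol
Conditions: i-Bu2AlH (2.2 equiv), CH2Cl2, −78 °C; aq. KNaC4H4O6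
Reagents that add atoms: none
Why: 1,2-Reduction of the conjugated ester by an electrophilic aluminium hydride gives the allylic alcohol; alkene geometry and aryl bromide are untouched.

Step 9
Reactants: 14 (2E)-3-[5-bromo-2-(methoxymethoxy)phenyl]prop-2-en-1-ol
Product: 15 (2E)-3-[5-bromo-2-(methoxymethoxy)phenyl]prop-2-en-1-yl methyl carbonate
Conditions: ClCO2Me (1.3 equiv), pyridine (2 equiv), CH2Cl2, 0 °C
Reagents that add atoms: methyl chloroformate, COC(=O)Cl
Why: Acylation of the primary allylic alcohol gives the linear carbonate, the leaving group used for iridium allyl formation.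

Step 10
Reactants: 8 (2E)-1-[2,4-bis(methoxymethoxy)phenyl]-5-methylhexa-2,5-dien-1-one; 10 [2,4-bis(methoxymethoxy)phenyl]zinc chloride; 15 (2E)-3-[5-bromo-2-(methoxymethoxy)phenyl]prop-2-en-1-yl methyl carbonate
Product: 17 (2R,3S)-1,3-bis[2,4-bis(methoxymethoxy)phenyl]-2-{(1R)-1-[5-bromo-2-(methoxymethoxy)phenyl]prop-2-en-1-yl}-5-methylhex-5-en-1-one, via (1Z,3S)-trimethylsilyl enol ether 16 (not isolated)
Conditions: [RhCl(C2H4)2]2 (2.5 mol %), (R,R)-2,5-diphenylbicyclo[2.2.2]octa-2,5-diene (5.5 mol %), 10 (1.3 equiv), Me3SiCl (1.5 equiv), THF, 20 °C; volatiles removed in vacuo; then 15 (1.5 equiv), [Ir(cod)Cl]2 (2 mol %), (Sa,S,S)-O,O′-(1,1′-binaphthalene-2,2′-diyl) N,N-bis(1-phenylethyl)phosphoramidite (4 mol %, pre-activated with n-PrNH2), CsF (4 equiv), THF–DME, 40 °C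
Reagents that add atoms: none
Why: Proposed new method: each stage is of a known type (rhodium-catalysed asymmetric 1,4-addition of arylzinc chlorides to enones with Me3SiCl trapping; iridium–phosphoramidite branched allylation of silyl enol ethers under fluoride activation), and the new element is running them in one flask on an acyclic, alpha-branched enol ether. In the first stage the aryl group passes from zinc to monovalent rhodium, the rhodium–aryl adds across C4=C5 of the s-cis enone, and Me3SiCl silylates the oxa-allyl rhodium to give Z-enol ether 16 and ZnCl2. In the second stage the cyclometalated iridium complex ionises carbonate 15 to an allyl complex of trivalent iridium; CsF frees the enolate and also converts the ZnCl2 into the zinc fluoride that the known allylation uses as co-activator; the enolate attacks the aryl-bearing allyl terminus on the face away from iridium, forming C3–C4. No ring closes. C5 (S) is set by the chiral diene on rhodium, which should expose the si face of C5; C3 (R) is set by the phosphoramidite, which fixes the face of the allyl ligand bound to iridium independently of the nucleophile. C4 is set by the substrate: in the Z-enolate the C5–H lies in the enolate plane to relieve A(1,3) strain and the allyl unit should enter anti to ArR, favouring the 4R epimer drawn; material epimeric at C4 is corrected in step 11. The step needs branched over linear allylation (inherent to iridium with aryl-substituted allyl units), C- over O-allylation, a single allylation (the C4–H of 17 sits between two tertiary carbons), and aryl transfer to the enone only (the 1,1-disubstituted alkene does not insert into rhodium–aryl).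

Step 11
Reactants: 17 (2R,3S)-1,3-bis[2,4-bis(methoxymethoxy)phenyl]-2-{(1R)-1-[5-bromo-2-(methoxymethoxy)phenyl]prop-2-en-1-yl}-5-methylhex-5-en-1-one
Product: 18 [2,4-bis(methoxymethoxy)phenyl]{(1R,2R,6S)-6-[2,4-bis(methoxymethoxy)phenyl]-2-[5-bromo-2-(methoxymethoxy)phenyl]-4-methylcyclohex-3-en-1-yl}methanone
Conditions: second-generation Grubbs catalyst (H2IMes)(PCy3)Cl2Ru=CHPh (5 mol %), CH2Cl2, 40 °C; SiO2 filtration; then NaOMe (0.5 equiv), MeOH–THF, 40 °C
Reagents that add atoms: none
Why: Ring-closing metathesis of the vinyl and methallyl groups forms the trisubstituted C1=C2 alkene of a six-membered ring with loss of ethene. After removal of ruthenium, methoxide equilibrates C4 through the ring enolate, so any material epimeric at C4 should converge on the isomer with ArS, aroyl and ArR all equatorial; C3 and C5 are not acidic and stay fixed.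

Step 12
Reactants: 19 3,5-dihydroxybenzaldehyde
Product: 20 3,5-bis(methoxymethoxy)benzaldehyde
Conditions: MOMCl (2.5 equiv), i-Pr2NEt (3 equiv), CH2Cl2, 0 °C to rt
Reagents that add atoms: chloromethyl methyl ether, COCCl
Why: O-alkylation of both phenols, as in step 1.

Step 13
Reactants: 20 3,5-bis(methoxymethoxy)benzaldehyde
Product: 21 1-ethenyl-3,5-bis(methoxymethoxy)benzene
Conditions: Ph3PCH3Br, KOt-Bu, THF, 0 °C to rt
Reagents that add atoms: methyltriphenylphosphonium bromide, C[P+](c1ccccc1)(c1ccccc1)c1ccccc1.[Br-]
Why: Wittig methylenation of an aryl aldehyde with the non-stabilised ylide.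

Step 14
Reactants: 18 [2,4-bis(methoxymethoxy)phenyl]{(1R,2R,6S)-6-[2,4-bis(methoxymethoxy)phenyl]-2-[5-bromo-2-(methoxymethoxy)phenyl]-4-methylcyclohex-3-en-1-yl}methanone; 21 1-ethenyl-3,5-bis(methoxymethoxy)benzene
Product: 22 [2,4-bis(methoxymethoxy)phenyl]{(1R,2R,6S)-6-[2,4-bis(methoxymethoxy)phenyl]-2-{5-[(E)-2-[3,5-bis(methoxymethoxy)phenyl]ethenyl]-2-(methoxymethoxy)phenyl}-4-methylcyclohex-3-en-1-yl}methanone
Conditions: Pd2(dba)3 (2.5 mol %), [HP(t-Bu)3]BF4 (10 mol %), Cy2NMe (1.5 equiv), 1,4-dioxane, 80 °C
Reagents that add atoms: none
Why: Mizoroki–Heck coupling; zerovalent palladium with a bulky electron-rich phosphine inserts into the electron-rich aryl bromide, adds to the terminal carbon of the styrene and eliminates to the E-stilbene. The hindered trisubstituted ring alkene is not a competitive acceptor, and C4 is already at its thermodynamic configuration under the amine base.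

Step 15
Reactants: 22 [2,4-bis(methoxymethoxy)phenyl]{(1R,2R,6S)-6-[2,4-bis(methoxymethoxy)phenyl]-2-{5-[(E)-2-[3,5-bis(methoxymethoxy)phenyl]ethenyl]-2-(methoxymethoxy)phenyl}-4-methylcyclohex-3-en-1-yl}methanone
Product: 23 (2,4-dihydroxyphenyl){(1R,2R,6S)-6-(2,4-dihydroxyphenyl)-2-{5-[(E)-2-(3,5-dihydroxyphenyl)ethenyl]-2-hydroxyphenyl}-4-methylcyclohex-3-en-1-yl}methanone
Conditions: 3 M aq. HCl, MeOH–THF, 40 °C, argon, dark
Reagents that add atoms: none
Why: Acid-catalysed acetal exchange removes all seven methoxymethyl groups as dimethoxymethane; mild acid and moderate temperature are chosen to avoid ketalisation and phenol addition to the ring alkene.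

**Compound list**

1 | 4-bromoresorcinol | Oc1ccc(Br)c(O)c1 | starting material
2 | 1-bromo-2,4-bis(methoxymethoxy)benzene | COCOc1ccc(Br)c(OCOC)c1 | intermediate
3 | acrolein | C=CC=O | starting material
4 | [2,4-bis(methoxymethoxy)phenyl]magnesium bromide | Br[Mg]c1ccc(OCOC)cc1OCOC | intermediate
5 | racemic 1-[2,4-bis(methoxymethoxy)phenyl]prop-2-en-1-ol | C=CC(O)c1ccc(OCOC)cc1OCOC | intermediate
6 | 1-[2,4-bis(methoxymethoxy)phenyl]prop-2-en-1-one | C=CC(=O)c1ccc(OCOC)cc1OCOC | intermediate
7 | 2-methylpenta-1,4-diene | CC(=C)CC=C | starting material
8 | (2E)-1-[2,4-bis(methoxymethoxy)phenyl]-5-methylhexa-2,5-dien-1-one | CC(=C)C/C=C/C(=O)c1ccc(OCOC)cc1OCOC | intermediate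
9 | [2,4-bis(methoxymethoxy)phenyl]lithium | [Li]c1ccc(OCOC)cc1OCOC | intermediate
10 | [2,4-bis(methoxymethoxy)phenyl]zinc chloride | Cl[Zn]c1ccc(OCOC)cc1OCOC | intermediate
11 | 5-bromo-2-hydroxybenzaldehyde | O=Cc1cc(Br)ccc1O | starting material
12 | 5-bromo-2-(methoxymethoxy)benzaldehyde | O=Cc1cc(Br)ccc1OCOC | intermediate
13 | ethyl (2E)-3-[5-bromo-2-(methoxymethoxy)phenyl]prop-2-enoate | CCOC(=O)/C=C/c1cc(Br)ccc1OCOC | intermediate
14 | (2E)-3-[5-bromo-2-(methoxymethoxy)phenyl]prop-2-en-1-ol | OC/C=C/c1cc(Br)ccc1OCOC | intermediate
15 | (2E)-3-[5-bromo-2-(methoxymethoxy)phenyl]prop-2-en-1-yl methyl carbonate | COC(=O)OC/C=C/c1cc(Br)ccc1OCOC | intermediate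
16 | {[(1Z,3S)-1,3-bis[2,4-bis(methoxymethoxy)phenyl]-5-methylhexa-1,5-dien-1-yl]oxy}trimethylsilane | C[Si](C)(C)O/C(c1ccc(OCOC)cc1OCOC)=C\[C@@H](c1ccc(OCOC)cc1OCOC)CC(C)=C | intermediate
17 | (2R,3S)-1,3-bis[2,4-bis(methoxymethoxy)phenyl]-2-{(1R)-1-[5-bromo-2-(methoxymethoxy)phenyl]prop-2-en-1-yl}-5-methylhex-5-en-1-one | C=C[C@@H](c1cc(Br)ccc1OCOC)[C@H](C(=O)c1ccc(OCOC)cc1OCOC)[C@@H](c1ccc(OCOC)cc1OCOC)CC(C)=C | intermediate
18 | [2,4-bis(methoxymethoxy)phenyl]{(1R,2R,6S)-6-[2,4-bis(methoxymethoxy)phenyl]-2-[5-bromo-2-(methoxymethoxy)phenyl]-4-methylcyclohex-3-en-1-yl}methanone | CC1=C[C@@H](c2cc(Br)ccc2OCOC)[C@H](C(=O)c2ccc(OCOC)cc2OCOC)[C@@H](c2ccc(OCOC)cc2OCOC)C1 | intermediate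
19 | 3,5-dihydroxybenzaldehyde | O=Cc1cc(O)cc(O)c1 | starting material
20 | 3,5-bis(methoxymethoxy)benzaldehyde | O=Cc1cc(OCOC)cc(OCOC)c1 | intermediate
21 | 1-ethenyl-3,5-bis(methoxymethoxy)benzene | C=Cc1cc(OCOC)cc(OCOC)c1 | intermediate
22 | [2,4-bis(methoxymethoxy)phenyl]{(1R,2R,6S)-6-[2,4-bis(methoxymethoxy)phenyl]-2-{5-[(E)-2-[3,5-bis(methoxymethoxy)phenyl]ethenyl]-2-(methoxymethoxy)phenyl}-4-methylcyclohex-3-en-1-yl}methanone (heptakis(methoxymethyl) ether of the target) | CC1=C[C@@H](c2cc(/C=C/c3cc(OCOC)cc(OCOC)c3)ccc2OCOC)[C@H](C(=O)c2ccc(OCOC)cc2OCOC)[C@@H](c2ccc(OCOC)cc2OCOC)C1 | intermediate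
23 | (2,4-dihydroxyphenyl){(1R,2R,6S)-6-(2,4-dihydroxyphenyl)-2-{5-[(E)-2-(3,5-dihydroxyphenyl)ethenyl]-2-hydroxyphenyl}-4-methylcyclohex-3-en-1-yl}methanone | CC1=C[C@@H](c2cc(/C=C/c3cc(O)cc(O)c3)ccc2O)[C@H](C(=O)c2ccc(O)cc2O)[C@@H](c2ccc(O)cc2O)C1 | target

**Step count and risk**

Total step count: 15. Longest linear sequence: 8 steps (steps 1, 2, 3, 4, 10, 11, 14, 15; the branch through steps 6 to 9 is equally long).

Step 10 (key step). The most likely failures are interference between the two catalytic stages and weak control in the allylation.
- Residual arylzinc can consume part of the allyl electrophile, which is why 15 is used in excess.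
- Zinc and silicon halides can slow ionisation of the carbonate or cause premature loss of the silyl group, returning the simple conjugate-addition ketone.
- The hindered, alpha-branched enolate may react slowly or with poor facial selectivity at the allyl terminus.
- Incomplete 1,2-induction at C4 is tolerated, because step 11 equilibrates that centre.

Fallback for step 10, from 8 and 10, using known chemistry in separate operations: the rhodium-catalysed addition with Me3SiCl is run alone and quenched with K2CO3 in MeOH to give (3S)-1,3-bis[2,4-bis(methoxymethoxy)phenyl]-5-methylhex-5-en-1-one F1, which is purified. F1 is enolised with LiN(SiMe3)2 in THF at −78 °C and silylated with Me3SiCl to give pure Z-enol ether 16, isolated by non-aqueous work-up. Compound 16 is then allylated with 15 under the separate iridium protocol (the same [Ir(cod)Cl]2–phosphoramidite catalyst, ZnF2 and CsF, DME, 50 °C). The sequence returns to the route at 17.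

Step 4. The risk is migration of the 1,1-disubstituted alkene into conjugation by ruthenium hydride species, together with oligomerisation of the electron-poor vinyl ketone before it is captured.

Fallback for step 4, from 5: the cross-metathesis with 7 is run on the allylic alcohol, which cannot polymerise by conjugate addition and gives no carbonyl-conjugated position to drive alkene migration. The product, racemic (2E)-1-[2,4-bis(methoxymethoxy)phenyl]-5-methylhexa-2,5-dien-1-ol F2, is then oxidised with MnO2 in CH2Cl2. The sequence returns to the route at 8.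

Step 14. The risk is slow oxidative addition into the electron-rich aryl bromide, arylation at the internal styrene carbon, and palladium hydride migration of the ring alkene on prolonged heating.

Fallback for step 14, from 21 and 18: styrene 21 undergoes cross-metathesis with 4,4,5,5-tetramethyl-2-vinyl-1,3,2-dioxaborolane and (H2IMes)(PCy3)Cl2Ru=CHPh to give 2-[(E)-2-[3,5-bis(methoxymethoxy)phenyl]ethenyl]-4,4,5,5-tetramethyl-1,3,2-dioxaborolane F3. A Suzuki–Miyaura coupling of F3 with 18 (Pd(dppf)Cl2, K3PO4, dioxane–water, 80 °C) fixes the regiochemistry by transmetalation instead of insertion. The sequence returns to the route at 22.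

Step 15. The risk is that, under Brønsted acid, the freed ortho-phenols of ArS and ArR add to the ketone (ketalisation) or to the ring alkene, and that formaldehyde equivalents from the acetals alkylate the resorcinol rings.

Fallback for step 15, from 22: the aryl acetals are exchanged without Brønsted acid using Me3SiOTf and 2,2′-bipyridyl in CH3CN at 0 °C, which should give the heptakis(trimethylsilyl) ether F4, with the acetal carbons captured on the bipyridyl. F4 is then hydrolysed with water at rt. The sequence returns to the route at 23.

**Further compounds**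

F1 | step 10 | (3S)-1,3-bis[2,4-bis(methoxymethoxy)phenyl]-5-methylhex-5-en-1-one | O=C(c1ccc(OCOC)cc1OCOC)C[C@@H](c1ccc(OCOC)cc1OCOC)CC(C)=C
F2 | step 4 | racemic (2E)-1-[2,4-bis(methoxymethoxy)phenyl]-5-methylhexa-2,5-dien-1-ol | CC(=C)C/C=C/C(O)c1ccc(OCOC)cc1OCOC
F3 | step 14 | 2-[(E)-2-[3,5-bis(methoxymethoxy)phenyl]ethenyl]-4,4,5,5-tetramethyl-1,3,2-dioxaborolane | COCOc1cc(/C=C/B2OC(C)(C)C(C)(C)O2)cc(OCOC)c1
F4 | step 15 | heptakis(trimethylsilyl) ether of 23, (1R,2R,6S) | CC1=C[C@@H](c2cc(/C=C/c3cc(O[Si](C)(C)C)cc(O[Si](C)(C)C)c3)ccc2O[Si](C)(C)C)[C@H](C(=O)c2ccc(O[Si](C)(C)C)cc2O[Si](C)(C)C)[C@@H](c2ccc(O[Si](C)(C)C)cc2O[Si](C)(C)C)C1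
A1 | alternative 1 | 1-[2,4-bis(methoxymethoxy)benzoyl]-2-[2,4-bis(methoxymethoxy)phenyl]-6-[5-(1,3-dioxolan-2-yl)-2-(methoxymethoxy)phenyl]-4-methylcyclohexa-1,4-diene, C3 as in the target | CC1=C[C@@H](c2cc(C3OCCO3)ccc2OCOC)C(C(=O)c2ccc(OCOC)cc2OCOC)=C(c2ccc(OCOC)cc2OCOC)C1
A2 | alternative 1 | 1-[2,4-bis(methoxymethoxy)phenyl]-2-{1-[2,4-bis(methoxymethoxy)phenyl]ethenyl}-3-[5-(1,3-dioxolan-2-yl)-2-(methoxymethoxy)phenyl]hex-4-yn-1-one, C3 as in the target, either C2 epimer | CC#C[C@@H](c1cc(C2OCCO2)ccc1OCOC)C(C(=O)c1ccc(OCOC)cc1OCOC)C(=C)c1ccc(OCOC)cc1OCOC
A3 | alternative 2 | all-cis 6-[2,4-bis(methoxymethoxy)phenyl]-2-[5-bromo-2-(methoxymethoxy)phenyl]-4-methylcyclohex-3-ene-1-carboxylic acid | CC1=C[C@@H](c2cc(Br)ccc2OCOC)[C@@H](C(=O)O)[C@@H](c2ccc(OCOC)cc2OCOC)C1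
A4 | alternative 2 | 4-[2,4-bis(methoxymethoxy)phenyl]-6-{(E)-2-[5-bromo-2-(methoxymethoxy)phenyl]ethenyl}-6-methyloxan-2-one, 4-aryl trans to 6-alkenyl | O=C1C[C@@H](c2ccc(OCOC)cc2OCOC)C[C@](C)(/C=C/c2cc(Br)ccc2OCOC)O1
A5 | alternative 3 | all-trans 5-[2,4-bis(methoxymethoxy)benzoyl]-4-[2,4-bis(methoxymethoxy)phenyl]-6-[5-bromo-2-(methoxymethoxy)phenyl]-2-methylcyclohex-2-en-1-one | CC1=C[C@H](c2ccc(OCOC)cc2OCOC)[C@@H](C(=O)c2ccc(OCOC)cc2OCOC)[C@H](c2cc(Br)ccc2OCOC)C1=O
A6 | alternative 3 | (2Z,5E)-5-[2,4-bis(methoxymethoxy)benzoyl]-4-[2,4-bis(methoxymethoxy)phenyl]-6-[5-bromo-2-(methoxymethoxy)phenyl]-2-methylhexa-2,5-dienal, C4 as C5 of the target | O=C/C(C)=C\[C@H](c1ccc(OCOC)cc1OCOC)/C(C(=O)c1ccc(OCOC)cc1OCOC)=C\c1cc(Br)ccc1OCOC
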